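The route rests on cutting the depside ester between the ring A carboxyl and O–C4 of ring B. This demands a ring B unit whose C4 hydroxyl alone is free. The key step exploits the 1,2,4,6 pattern of ring B (C1 carboxyl, C2–O, C4–O, C6 pentyl). A 2-pyrone already holding C1, C2, C3 and C6 takes up C4 and C5 from a bis-silyl ketene acetal, loses CO2 and silanol, and emerges as the arene with C4–O as an acid-labile silyl ether. The precursor is a 6-pentyl-2-pyrone carrying a benzyl ester at its C5 and a benzyl ether at its C4. Ring A receives its C3' chlorine by directed lithiation between two methoxy groups.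

Key step: step 4

Numbering: on ring B, C1 bears the carboxyl group, C2 the hydroxyl, C4 the depside oxygen and C6 the pentyl chain. Ring A is numbered C1' to C6' in the same sense (C2' OH, C3' Cl, C4' OMe, C6' propyl). Pyrone C5, C4, C3 and C6 become ring B C1, C2, C3 and C6. The target has no stereocentre.

Assumption: electrophilic chlorination of a 2-hydroxy-4-methoxy-6-alkylbenzoyl ring is taken to favour C5' over C3', so chlorine is introduced by lithiation before the carbonyl carbon is attached. The C2' hydroxyl stays unprotected in the coupling, so only two benzyl groups must be removed in the presence of C–Cl.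

Step 1
Reactants: 1 dibenzyl 3-oxopentanedioate; 2 hexanoyl chloride
Product: 4 benzyl 4-hydroxy-2-oxo-6-pentyl-2H-pyran-5-carboxylate, via acylated oxoglutarate 3 (not isolated)
Conditions: MgCl2, pyridine, CH2Cl2, 0 °C to rt; dilute aq. HCl wash; crude 3, DBU, toluene, 80 °C; dilute aq. HCl
Reagents that add atoms: none
Why: Soft-enolisation C-acylation of the magnesium chelate of the β-keto diester (at one of two equivalent CH2 groups) gives a 3,5-dioxo ester whose hexanoyl enol oxygen can reach only the distal benzyl ester in a six-membered closure, the standard DBU-promoted lactonisation to a 4-hydroxy-2-pyrone.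

Step 2
Reactants: 4 benzyl 4-hydroxy-2-oxo-6-pentyl-2H-pyran-5-carboxylate
Product: 5 benzyl 4-(benzyloxy)-2-oxo-6-pentyl-2H-pyran-5-carboxylate
Conditions: BnOH, PPh3, DIAD, THF, 0 °C to rt
Reagents that add atoms: benzyl alcohol, OCc1ccccc1
Why: Mitsunobu etherification of the acidic vinylogous carboxylic acid OH is known to alkylate O4 on 4-hydroxy-2-pyrones, which avoids the C3-benzylation and 2-alkoxy-4-pyrone formation that a benzyl halide and base can give, and it removes the proton that would destroy the ketene acetal in step 4.

Step 3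
Reactants: 6 trimethylsilyl acetate
Product: 8 1,1-bis(trimethylsilyloxy)ethene, via lithium enolate 7 (not isolated)
Conditions: LDA (LiN(i-Pr)2), THF, −78 °C; TMSCl, −78 °C to rt; filtration under Ar, distillation
Reagents that add atoms: chlorotrimethylsilane, C[Si](C)(C)Cl
Why: Ester enolate O-silylation, that is kinetic deprotonation of the silyl ester and trapping on oxygen with TMSCl, is the established preparation of ketene bis(trimethylsilyl) acetals, and distillation should remove any C-silylated isomer.

Step 4
Reactants: 5 benzyl 4-(benzyloxy)-2-oxo-6-pentyl-2H-pyran-5-carboxylate; 8 1,1-bis(trimethylsilyloxy)ethene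
Product: 12 benzyl 2-(benzyloxy)-4-hydroxy-6-pentylbenzoate, via bridged lactone 9 (not isolated), via cyclohexadiene 10 (not isolated), via aryl silyl ether 11 (not isolated)
Conditions: 8 (5 equiv), toluene (concentrated), sealed tube, 140 °C; then dilute aq. HCl, THF, rt
Reagents that add atoms: none
Why: Bond formation is led by the nucleophilic methylene carbon of 8, which engages pyrone C6 (β to the C5 ester and the vinylogous terminus of the lactone carbonyl), while the dioxygenated carbon of 8 joins pyrone C3, so ring B bonds C5–C6 and C3–C4 arise in one inverse-electron-demand Diels–Alder event that is probably concerted but highly asynchronous. Ring B is therefore closed by an intermolecular (4+2) cycloaddition, four ring carbons (C6, C1, C2, C3) coming from the pyrone diene and two (C4, C5) from the dienophile, with the 2-oxabicyclo[2.2.2]octenone 9 as first product. At the reaction temperature 9 undergoes cycloreversion with extrusion of CO2 to diene 10, 1,2-elimination of trimethylsilanol across C4–C5 aromatises 10 to silyl ether 11, and dilute acid then frees phenol 12. The closest known reaction type is the conversion of 2-pyrone-5-carboxylates (coumalates) into 4-alkoxybenzoates by dialkyl ketene acetals; relative to those cases the benzyloxy donor on pyrone C4 and the fully substituted C6 should lower the rate, which is answered by excess 8, high concentration and 140 °C. The selectivity required is regiochemical only and is secured by this polarity match, which places the new oxygen para to C1 and meta to the pentyl chain, and since both oxygens on C4 of 10 carry the same silyl group the elimination cannot give two products. The bridgehead stereocentres of 9 are tied to each other by the bicycle, form as a racemate and disappear on aromatisation, so no stereocontrol is needed.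

Step 5
Reactants: 13 5-propylbenzene-1,3-diol
Product: 14 1,3-dimethoxy-5-propylbenzene
Conditions: (MeO)2SO2, K2CO3, acetone, reflux
Reagents that add atoms: dimethyl sulfate, COS(=O)(=O)OC
Why: Williamson-type O-methylation of both phenols with a hard methylating agent and carbonate base is a routine conversion of 5-alkylresorcinols.

Step 6
Reactants: 14 1,3-dimethoxy-5-propylbenzene
Product: 16 2-chloro-1,3-dimethoxy-5-propylbenzene, via aryllithium 15 (not isolated)
Conditions: n-BuLi, THF, 0 °C to rt; C2Cl6, −78 °C to rt
Reagents that add atoms: hexachloroethane, ClC(Cl)(Cl)C(Cl)(Cl)Cl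
Why: In this directed ortho-metalation the two methoxy groups cooperatively steer lithiation to the carbon between them and hexachloroethane transfers electrophilic chlorine to the aryllithium, which fixes the halogen at the future C3' without relying on electrophilic regioselectivity.

Step 7
Reactants: 16 2-chloro-1,3-dimethoxy-5-propylbenzene
Product: 18 3-chloro-2,4-dimethoxy-6-propylbenzaldehyde, via chloro ether 17 (not isolated)
Conditions: Cl2CHOMe, TiCl4, CH2Cl2, −78 to 0 °C; then ice-water
Reagents that add atoms: dichloromethyl methyl ether, COC(Cl)Cl; water, O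
Why: In this Rieche formylation the only open ring positions are two equivalent carbons, each ortho to one methoxy group and para to the other, so a single aldehyde can form and the deactivating formyl group stops a second substitution.

Step 8
Reactants: 18 3-chloro-2,4-dimethoxy-6-propylbenzaldehyde
Product: 20 3-chloro-2-hydroxy-4-methoxy-6-propylbenzaldehyde, via boron chelate 19 (not isolated)
Conditions: BCl3, CH2Cl2, −78 to 0 °C; then H2O
Reagents that add atoms: none
Why: In this chelation-controlled Lewis-acid ether cleavage BCl3 binds the aldehyde oxygen and the neighbouring C2' methoxy oxygen in a six-membered chelate and chloride removes only that methyl group, the C4' methoxy group lacking such activation at this temperature.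

Step 9
Reactants: 20 3-chloro-2-hydroxy-4-methoxy-6-propylbenzaldehyde
Product: 21 3-chloro-2-hydroxy-4-methoxy-6-propylbenzoic acid
Conditions: NaClO2, NaH2PO4, 2-methyl-2-butene (large excess), t-BuOH–THF–H2O, 0 °C to rt
Reagents that add atoms: sodium chlorite, [Na+].[O-]Cl=O
Why: In this Pinnick oxidation chlorous acid converts the aldehyde into the acid, and the excess alkene intercepts hypochlorous acid before it can chlorinate the open C5' position of the phenol.

Step 10
Reactants: 21 3-chloro-2-hydroxy-4-methoxy-6-propylbenzoic acid; 12 benzyl 2-(benzyloxy)-4-hydroxy-6-pentylbenzoate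
Product: 23 benzyl 2-(benzyloxy)-4-[(3-chloro-2-hydroxy-4-methoxy-6-propylbenzoyl)oxy]-6-pentylbenzoate, via mixed anhydride 22 (not isolated)
Conditions: (CF3CO)2O, toluene, rt
Reagents that add atoms: none
Why: In this mixed-anhydride esterification with trifluoroacetic anhydride, the classical depside coupling, the di-ortho-substituted acid is activated as its acyl trifluoroacetate and is taken up by the only free and unhindered phenol, C4–OH of 12, while the C2' hydroxyl, hydrogen-bonded to the carbonyl and flanked by chlorine, stays unacylated.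

Step 11
Reactants: 23 benzyl 2-(benzyloxy)-4-[(3-chloro-2-hydroxy-4-methoxy-6-propylbenzoyl)oxy]-6-pentylbenzoate
Product: 24 4-[(3-chloro-2-hydroxy-4-methoxy-6-propylbenzoyl)oxy]-2-hydroxy-6-pentylbenzoic acid (target)
Conditions: H2 (1 atm), 10% Pd/C, EtOAc, rt, stopped after uptake of 2 equiv H2
Reagents that add atoms: none
Why: Catalytic hydrogenolysis should cleave the benzylic C–O bonds of the benzyl ester and benzyl ether faster than the C3'–Cl bond of the electron-rich ring when the medium is neutral and free of base and the reaction is stopped at the calculated uptake.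

Compound list
1 | dibenzyl 3-oxopentanedioate (dibenzyl 3-oxoglutarate) | O=C(CC(=O)OCc1ccccc1)CC(=O)OCc1ccccc1 | starting material
2 | hexanoyl chloride | CCCCCC(Cl)=O | starting material
3 | dibenzyl 2-hexanoyl-3-oxopentanedioate (keto form drawn; enolised and configurationally labile) | CCCCCC(=O)C(C(=O)OCc1ccccc1)C(=O)CC(=O)OCc1ccccc1 | intermediate
4 | benzyl 4-hydroxy-2-oxo-6-pentyl-2H-pyran-5-carboxylate | CCCCCC1=C(C(=O)OCc2ccccc2)C(O)=CC(=O)O1 | intermediate
5 | benzyl 4-(benzyloxy)-2-oxo-6-pentyl-2H-pyran-5-carboxylate | CCCCCC1=C(C(=O)OCc2ccccc2)C(OCc2ccccc2)=CC(=O)O1 | intermediate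
6 | trimethylsilyl acetate | CC(=O)O[Si](C)(C)C | starting material
7 | lithium 1-(trimethylsilyloxy)ethenolate | [Li]OC(=C)O[Si](C)(C)C | intermediate
8 | 1,1-bis(trimethylsilyloxy)ethene | C=C(O[Si](C)(C)C)O[Si](C)(C)C | intermediate
9 | benzyl 5-(benzyloxy)-3-oxo-1-pentyl-8,8-bis(trimethylsilyloxy)-2-oxabicyclo[2.2.2]oct-5-ene-6-carboxylate (racemic, one enantiomer drawn) | CCCCC[C@@]12CC(O[Si](C)(C)C)(O[Si](C)(C)C)[C@@H](C(=O)O1)C(OCc1ccccc1)=C2C(=O)OCc1ccccc1 | intermediate
10 | benzyl 6-(benzyloxy)-2-pentyl-4,4-bis(trimethylsilyloxy)cyclohexa-1,5-diene-1-carboxylate | CCCCCC1=C(C(=O)OCc2ccccc2)C(OCc2ccccc2)=CC(O[Si](C)(C)C)(O[Si](C)(C)C)C1 | intermediate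
11 | benzyl 2-(benzyloxy)-6-pentyl-4-(trimethylsilyloxy)benzoate | CCCCCc1cc(O[Si](C)(C)C)cc(OCc2ccccc2)c1C(=O)OCc1ccccc1 | intermediate
12 | benzyl 2-(benzyloxy)-4-hydroxy-6-pentylbenzoate | CCCCCc1cc(O)cc(OCc2ccccc2)c1C(=O)OCc1ccccc1 | intermediate
13 | 5-propylbenzene-1,3-diol | CCCc1cc(O)cc(O)c1 | starting material
14 | 1,3-dimethoxy-5-propylbenzene | CCCc1cc(OC)cc(OC)c1 | intermediate
15 | (2,6-dimethoxy-4-propylphenyl)lithium | [Li]c1c(OC)cc(CCC)cc1OC | intermediate
16 | 2-chloro-1,3-dimethoxy-5-propylbenzene | CCCc1cc(OC)c(Cl)c(OC)c1 | intermediate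
17 | 2-chloro-4-[chloro(methoxy)methyl]-1,3-dimethoxy-5-propylbenzene (racemic) | CCCc1cc(OC)c(Cl)c(OC)c1C(Cl)OC | intermediate
18 | 3-chloro-2,4-dimethoxy-6-propylbenzaldehyde | CCCc1cc(OC)c(Cl)c(OC)c1C=O | intermediate
19 | (2-chloro-6-formyl-3-methoxy-5-propylphenoxy)dichloroborane | CCCc1cc(OC)c(Cl)c(OB(Cl)Cl)c1C=O | intermediate
20 | 3-chloro-2-hydroxy-4-methoxy-6-propylbenzaldehyde | CCCc1cc(OC)c(Cl)c(O)c1C=O | intermediate
21 | 3-chloro-2-hydroxy-4-methoxy-6-propylbenzoic acid | CCCc1cc(OC)c(Cl)c(O)c1C(=O)O | intermediate
22 | 3-chloro-2-hydroxy-4-methoxy-6-propylbenzoic trifluoroacetic anhydride | CCCc1cc(OC)c(Cl)c(O)c1C(=O)OC(=O)C(F)(F)F | intermediate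
23 | benzyl 2-(benzyloxy)-4-[(3-chloro-2-hydroxy-4-methoxy-6-propylbenzoyl)oxy]-6-pentylbenzoate | CCCCCc1cc(OC(=O)c2c(CCC)cc(OC)c(Cl)c2O)cc(OCc2ccccc2)c1C(=O)OCc1ccccc1 | intermediate
24 | 4-[(3-chloro-2-hydroxy-4-methoxy-6-propylbenzoyl)oxy]-2-hydroxy-6-pentylbenzoic acid (CNP0329756.0) | CCCCCc1cc(OC(=O)c2c(CCC)cc(OC)c(Cl)c2O)cc(O)c1C(=O)O | target

Total step count: 11.
Longest linear sequence: 7 steps (13 → 14 → 16 → 18 → 20 → 21 → 23 → 24). The ring B branch contributes 5 steps to the target (1 → 4 → 5 → 12 → 23 → 24), and step 3 supplies the dienophile.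

Steps most likely to fail

Step 4. The cycloaddition may be outrun by thermal O-to-C silyl migration and protonolysis of the ketene acetal, because the benzyloxy donor on pyrone C4 and the fully substituted C6 make the pyrone a sluggish diene.
- The fallback gives up the pyrone as the source of ring B and relies instead on hydrogen-bond differentiation of the two ring B hydroxyls. It sets out from acid 21.
- Purchased olivetolic acid F1 is converted with BnBr and KHCO3 in DMF into benzyl 2,4-dihydroxy-6-pentylbenzoate F2.
- 21 and F2 are joined with (CF3CO)2O in toluene by way of 22. The C2 hydroxyl, chelated to the ester carbonyl, stays free and only C4–OH is acylated, giving the depside benzyl ester F3.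
- Hydrogenolysis (H2, Pd/C, EtOAc) comes back to the route at 24.

Step 11. Hydrodechlorination at C3' may compete with cleavage of the two benzyl groups.
- The fallback replaces reduction by Lewis-acid dealkylation. It sets out from 23, which is treated with BCl3 and pentamethylbenzene as cation scavenger in CH2Cl2 at −78 °C.
- The benzyl ether and benzyl ester, both held around the ring B carbonyl, should be cleaved. The C–Cl bond, the unchelated C4' methoxy group and the depside ester are left.
- Aqueous work-up comes back to the route at 24. No new compound is made (F0).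

Step 10. Acylation by the hindered acid may be slow enough for acid-induced loss of the C2 benzyl ether or decarboxylation of 21 to intervene.
- The fallback changes to a protected acid chloride under basic conditions. It sets out from aldehyde 20.
- BnBr and K2CO3 in DMF should give 2-(benzyloxy)-3-chloro-4-methoxy-6-propylbenzaldehyde F4.
- Pinnick oxidation gives 2-(benzyloxy)-3-chloro-4-methoxy-6-propylbenzoic acid F5, and (COCl)2 with catalytic DMF in CH2Cl2 gives the acid chloride F6.
- Reaction of F6 with phenol 12 (Et3N, DMAP, CH2Cl2) gives the tribenzyl depside F7.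
- Hydrogenolysis of all three benzyl groups (H2, Pd/C, EtOAc) comes back to the route at 24.

Further compounds
F1 | step 4 | olivetolic acid (2,4-dihydroxy-6-pentylbenzoic acid, purchased) | CCCCCc1cc(O)cc(O)c1C(=O)O
F2 | step 4 | benzyl 2,4-dihydroxy-6-pentylbenzoate | CCCCCc1cc(O)cc(O)c1C(=O)OCc1ccccc1
F3 | step 4 | benzyl 4-[(3-chloro-2-hydroxy-4-methoxy-6-propylbenzoyl)oxy]-2-hydroxy-6-pentylbenzoate | CCCCCc1cc(OC(=O)c2c(CCC)cc(OC)c(Cl)c2O)cc(O)c1C(=O)OCc1ccccc1
F0 | step 11 | none | none
F4 | step 10 | 2-(benzyloxy)-3-chloro-4-methoxy-6-propylbenzaldehyde | CCCc1cc(OC)c(Cl)c(OCc2ccccc2)c1C=O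
F5 | step 10 | 2-(benzyloxy)-3-chloro-4-methoxy-6-propylbenzoic acid | CCCc1cc(OC)c(Cl)c(OCc2ccccc2)c1C(=O)O
F6 | step 10 | 2-(benzyloxy)-3-chloro-4-methoxy-6-propylbenzoyl chloride | CCCc1cc(OC)c(Cl)c(OCc2ccccc2)c1C(Cl)=O
F7 | step 10 | benzyl 2-(benzyloxy)-4-{[2-(benzyloxy)-3-chloro-4-methoxy-6-propylbenzoyl]oxy}-6-pentylbenzoate | CCCCCc1cc(OC(=O)c2c(CCC)cc(OC)c(Cl)c2OCc2ccccc2)cc(OCc2ccccc2)c1C(=O)OCc1ccccc1
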